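The slowness of these flasks is what needs reckoning, not their end: the coupling step runs one way, so we expect substrate, given time, to pass over to target, and the question is how fast.

in all of them: gas 8.6 mM (held)
- teal: substrate 0.028 M; run made earlier
- blue: substrate 0.064 M; run made earlier
- amber: substrate 0.18 M; run made earlier
- gamma: substrate 0.050 M; time 5.0 min
- eta: substrate 0.080 M; time 5.0 min
- beta: substrate 0.15 M; time 5.0 min
- delta: substrate 0.10 M; time 5.0 min
- alpha: substrate 0.030 M; time 5.0 min

| run | time / min | target / % | substrate / % |
|---|---|---|---|
| teal | 0.417 | 8 | 91 |
| teal | 0.833 | 18 | 85 |
| teal | 1.33 | 26 | 78 |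
| teal | 2.50 | 33 | 66 |
| teal | 5.00 | 53 | 47 |
| blue | 0.417 | 8 | 94 |
| blue | 1.33 | 15 | 86 |
| blue | 2.50 | 24 | 78 |
| blue | 4.00 | 36 | 66 |
| blue | 5.00 | 39 | 61 |
| amber | 0.417 | 5 | 98 |
| amber | 1.33 | 8 | 93 |
| amber | 2.50 | 13 | 88 |
| amber | 4.00 | 21 | 83 |
| amber | 5.00 | 22 | 78 |

(each reading ± 1.5 percentage points)

- for target the crystals are counted in
- as a solid, counted per litre of solution: crystals
- at the start none of coupling partner is dissolved
- the analysis behind the earlier runs scatters by 1.5 percentage points, standard deviation
- candidate steps: substrate <-> intermediate + leaving ligand; coupling partner + intermediate -> target; gas <-> coupling partner; crystals <-> target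

1. the flasks put in order of amount of target, in percent of the substrate charged, best first, at 5.0 min (gamma / eta / beta / delta / alpha)
2. the amount of target, in percent of the substrate charged of the flask you put first, at 5.0 min
3. the amount of target, in percent of the substrate charged of the flask you put last, at 5.0 min

We read the runs as a pre-equilibrium. Substrate S reversibly sheds its leaving ligand, one ligand for each target T made, so ligand stands about as high as T and holds the intermediate down in inverse proportion to T. With the gas held we take the coupling partner as steady, which gives dT/dt = bS/T. Integrating, and taking S on average as c(1 − x/2) for a charge c with fraction x turned to target at time t, gives b = c·x·x/[2t(1 − x/2)].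

At 5.00 min teal gives 1.07 mM/min, blue 1.21 mM/min and amber 0.979 mM/min, as readings with their scatter. Their mean, 1.09 mM/min, is our brake constant b, the rate of target when substrate and target stand equal.

Alpha is the near twin of teal, 0.030 M against 0.028 M, and we expect the two to end close, since in our reckoning the charge enters x through bt/c, and at equal time and b the two charges differ by a ratio of 1.07. Solving for x, we reckon 51.8% for alpha, against teal's reading of 53%. For beta, the largest charge, we reckon 25.2%, and in our reckoning, with b and t held, x falls as c rises, so we rank the flasks by rising charge.

The forecast gives alpha > gamma > eta > delta > beta, with 50% and 25%, on the ground that “Lowest substrate is best”, and its top stands a little below our alpha.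

The flasks give alpha > gamma > eta > delta > beta, with alpha at 53.2% and beta at 25.1%.

    substrate ⇌ intermediate + leaving ligand (K = 1.49 × 10⁻⁶ M, k = 0.00694 /s)
    coupling partner + intermediate → target (k = 3910 /M/s)
    gas ⇌ coupling partner, rate k3*(csat - [coupling partner]) (kL = 0.0296 /s)
    crystals ⇌ target, rate k4*(cs4 - [target]) while solid is left; crystals form when [target] > cs4 (solubility = 35.0 mM, k = 0.142 /s)

In alpha at 1.26 min the intermediate falls back 1.4 times faster than it goes on to target. At that moment in alpha, each step taken net, the uptake of gas makes coupling partner 1.45 times faster than the coupling step turns it into target. Alpha's own result returns b = 1.16 mM/min, against our 1.09 mM/min. Put to the neighbour flask, alpha with 0.051 M of substrate, our b gives 41.1%, and that flask holds 43.4% of target.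

The runs stem from a simulated flask for substances that don't exist; scatter was added.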